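The earlier runs and the new flask come from a simulation for substances that don't exist; scatter was added.

- amber: substrate 0.69 M; first nucleophile 0.828 M; second nucleophile 0.69 M; the very flask that is asked about, followed so far
- flask: substrate 0.69 M; first nucleophile 0.828 M; second nucleophile 0.690 M; time 12 min

amber run (percent of the substrate charged)

| time / s | other capture product / % | target / % | substrate / % |
|---|---|---|---|
| 20.0 | 11.8 | 17.1 | 65.3 |
| 40.0 | 19.9 | 30.3 | 42.9 |
| 60.0 | 25.7 | 37.7 | 28.9 |
| 80.0 | 30.5 | 43.6 | 18.9 |

(each reading ± 0.5 percentage points)

* ratio of other capture product to target at 2.0 s
* ratio of other capture product to target at 12 min

- the earlier runs were read with a standard deviation of 0.5 percentage points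

Slowness is the first thing to read here: the substrate decays like a single first-order lag. You can build the amber run, which is this very flask followed so far, one process at a time. I assume that the first nucleophile makes the target and the second makes the other capture product.

1. **Main step.** With the substrate decay alone, the readings give a half-life of 33.5 s. I take this as the rate-limiting step, with the substrate slowly forming an intermediate. It gives the pace but no ratio.

2. **Add the two captures.** Let B and D be the concentrations of the first and second nucleophile, and P and Q the amounts of target and other capture product. I let each nucleophile take the intermediate at a rate proportional to its own concentration. Dividing one rate by the other removes both time and the intermediate: dQ/dP = s·D/B. Here s is the selectivity factor, the second nucleophile's capture constant over the first's. Integrated, s is ln(fraction of D left) over ln(fraction of B left), and the last reading of the amber run gives 0.806. At 2.0 s, far shorter than the half-life, I use the charges, so my ratio is s·D/B = 0.672.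

3. **Add depletion.** At 80.0 s, the consumed charges raise s·D/B to 0.733, higher than at the start. I split the remaining 18.9% of substrate at that ratio, which gives 38.5% other capture product and 54.5% target. My ratio at 12 min is therefore 0.706.

4. **The rest.** At 80.0 s, the amber readings leave 7.00% of the charge unaccounted for. I leave that amount outside the split.

The forecast gives 0.65 (0.59 to 0.71) at 2.0 s and 0.72 (0.66 to 0.82) at 12 min, close to my 0.672 and 0.706 but not the same. Its upper margin has this ground: “Later conversion of the products can't be excluded, so the upper range stays wider.”

The flask gives 0.659 at 2.0 s and 0.697 at 12 min.

    substrate → intermediate (k = 0.0200 s⁻¹)
    substrate + intermediate → side product (k = 0.110 L mol⁻¹ s⁻¹)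
    first nucleophile + intermediate → target (k = 0.760 L mol⁻¹ s⁻¹)
    second nucleophile + intermediate → other capture product (k = 0.600 L mol⁻¹ s⁻¹)

This flask ends with 54.4% target against 38.0% other capture product, and 55% of the first nucleophile's charge remains. From that remainder, s puts the second nucleophile at 61.8% of its own charge, and the flask holds 62%. Now take the neighbouring flask with 1.2 M of second nucleophile, everything else held. The same reckoning gives s·D/B = 1.17 at the start, and that flask gives 1.15 at 2.0 s. At 12.0 min it holds 51.3% other capture product against 42.9% target, a ratio of 1.20.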